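Each lactone ring is cut at C4–C4a and C1–O2 into a benzoic acid and (R)-propylene oxide, and the dimer is cut at the C4–O–C6' ether into two differently masked copies of one cis-4-hydroxyisochromanone. The key step uses two features of that ring: C4a carries the sole hydrogen flanking the C1 carboxyl, and C3 is an O-bound carbon with a methyl group. Carboxylate-guided palladation at C4a, epoxide opening at CH2 and lactonisation therefore assemble the ring in one operation, with (3R) purchased. The precursor is 3-methoxy-2,4-bis(pivaloyloxy)benzoic acid; its electron-poor, base-labile pivalates permit the later radical oxidation at C4 and a mild final unmasking.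

Key step: step 3

Remark (stereochemistry): read from the SMILES, unit 1 is (3R,4S) with 3-methyl and 4-aryloxy trans, and unit 2 is (3'R,4'R) with 3'-methyl and 4'-hydroxyl cis; (R)-propylene oxide maps onto (3R) and (3'R) without change of descriptor.

Remark (protecting groups): aryl pivalates are assumed to be inert to Pd(OAc)2/KOAc in HFIP near room temperature; the chelated 8'-hydroxyl is left free in the ether-forming step because only the 6'-hydroxyl is acidic and accessible enough to react.

Step 1
Reactants: 1 2-methoxyresorcinol (2-methoxybenzene-1,3-diol)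
Product: 2 2,4-dihydroxy-3-methoxybenzoic acid
Conditions: KHCO3 (4 equiv), CO2 (balloon), glycerol, 130 °C; then aq. HCl
Reagents that add atoms: carbon dioxide, O=C=O
Why: Kolbe–Schmitt carboxylation, in which the potassium phenoxide attacks CO2 at C4 (equivalent to C6 by symmetry), the only position ortho to one hydroxyl and para to the other, to give a chelation-stabilised salicylate.

Step 2
Reactants: 2 2,4-dihydroxy-3-methoxybenzoic acid
Product: 4 3-methoxy-2,4-bis(pivaloyloxy)benzoic acid, via mixed pivalic anhydride 3 (not isolated)
Conditions: PivCl (3.5 equiv), pyridine, DMAP (cat.), CH2Cl2, 0 → 40 °C; then H2O/THF, rt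
Reagents that add atoms: pivaloyl chloride, CC(C)(C)C(Cl)=O; water, O (hydrolysis of the anhydride at the aroyl carbonyl)
Why: DMAP-catalysed acylation (nucleophilic acyl substitution) pivaloylates both phenols and the carboxyl group, and the mixed anhydride is far more water-sensitive than a hindered aryl pivalate, so mild hydrolysis should return only the free acid.

Step 3
Reactants: 4 3-methoxy-2,4-bis(pivaloyloxy)benzoic acid; 5 (R)-propylene oxide
Product: 7 (R)-7-methoxy-3-methyl-6,8-bis(pivaloyloxy)isochroman-1-one, via hydroxy acid 6 (not isolated)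
Conditions: Pd(OAc)2 (5 mol%), N-acetyl-L-tert-leucine (10 mol%), KOAc (1 equiv), 5 (3 equiv), HFIP, 25–40 °C, sealed tube
Reagents that add atoms: none
Why: Pd(OAc)2 with the mono-N-protected amino acid binds the potassium carboxylate and cleaves the C4a–H bond (C6–H of acid 4) by concerted metalation–deprotonation, giving a five-membered palladacycle of divalent palladium; the aryl–palladium bond then opens epoxide 5 at its unsubstituted carbon in an SN2-like, redox-neutral step (C4–C4a), and protonolysis releases hydroxy acid 6. The closest known reaction type is the palladium-catalysed, carboxylate-directed ortho C–H alkylation of benzoic acids with terminal epoxides, which delivers 3-substituted isochroman-1-ones. The lactone ring closes by 6-exo-trig acyl substitution of the C3 hydroxyl on the C1 carboxyl (C1–O2), which should be spontaneous in HFIP. No stereocenter is created: the C3–O bond of the epoxide is never broken, so (R)-5 is carried over as (3R). Site selectivity is secured because the second ortho position carries a pivalate and C4a–H is the only ortho hydrogen, regioselectivity of opening by the steric difference between CH2 and CH(CH3), and chemoselectivity by hindered pivalates that neither bind palladium strongly nor transfer acyl under these mild conditions.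

Step 4
Reactants: 7 (R)-7-methoxy-3-methyl-6,8-bis(pivaloyloxy)isochroman-1-one
Product: 9 (3R)-4-hydroxy-7-methoxy-3-methyl-6,8-bis(pivaloyloxy)isochroman-1-one (C4 epimer mixture), via 4-bromide 8 (not isolated)
Conditions: NBS (1.05 equiv), AIBN (cat.), PhCF3, 85 °C; then Ag2CO3, acetone/H2O, rt, dark
Reagents that add atoms: water, O; N-bromosuccinimide, O=C1CCC(=O)N1Br (its bromine stays only in intermediate 8)
Why: Wohl–Ziegler radical bromination abstracts the benzylic C4–H, nuclear bromination at C5 being disfavoured on the ester-deactivated ring, and silver-assisted SN1-type solvolysis of the secondary benzylic bromide gives the alcohol, whose C4 configuration is irrelevant because it is erased in step 5.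

Step 5
Reactants: 9 (3R)-4-hydroxy-7-methoxy-3-methyl-6,8-bis(pivaloyloxy)isochroman-1-one (C4 epimer mixture)
Product: 10 (3R)-7-methoxy-3-methyl-6,8-bis(pivaloyloxy)isochromane-1,4-dione
Conditions: Dess–Martin periodinane, CH2Cl2, 0 °C → rt
Reagents that add atoms: none
Why: Dess–Martin oxidation of a secondary benzylic alcohol runs under non-basic conditions, so the C3–H alpha to the new ketone should not be enolised and (3R) is kept.

Step 6
Reactants: 10 (3R)-7-methoxy-3-methyl-6,8-bis(pivaloyloxy)isochromane-1,4-dione
Product: 11 (3R,4R)-4-hydroxy-7-methoxy-3-methyl-6,8-bis(pivaloyloxy)isochroman-1-one (3,4-cis)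
Conditions: NaBH4, CeCl3·7H2O, MeOH/THF, −78 °C; AcOH quench at −78 °C
Reagents that add atoms: none
Why: Luche reduction (1,2-hydride addition accelerated by CeCl3), in which hydride should add to the C4 carbonyl from the face opposite the C3 methyl group that projects from the nearly planar lactone ring, placing the hydroxyl cis to the methyl (4R), while the low temperature and cold acidic quench spare lactone, aryl pivalates and the enolisable C3–H.

Step 7
Reactants: 11 (3R,4R)-4-hydroxy-7-methoxy-3-methyl-6,8-bis(pivaloyloxy)isochroman-1-one (one portion; the rest is kept for step 9)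
Product: 12 (3R,4R)-4-(tert-butyldimethylsilyloxy)-7-methoxy-3-methyl-6,8-bis(pivaloyloxy)isochroman-1-one
Conditions: TBSOTf, 2,6-lutidine, CH2Cl2, −40 → 0 °C
Reagents that add atoms: tert-butyldimethylsilyl triflate, CC(C)(C)[Si](C)(C)OS(=O)(=O)C(F)(F)F
Why: Silyl ether formation with a silyl triflate and a hindered pyridine base is fast for secondary alcohols and leaves esters untouched, masking the C4 oxygen so that only a phenol of this half can react in step 9.

Step 8
Reactants: 12 (3R,4R)-4-(tert-butyldimethylsilyloxy)-7-methoxy-3-methyl-6,8-bis(pivaloyloxy)isochroman-1-one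
Product: 13 (3R,4R)-4-(tert-butyldimethylsilyloxy)-6,8-dihydroxy-7-methoxy-3-methylisochroman-1-one
Conditions: K2CO3 (3 equiv), MeOH, 0 °C → rt; then 1 M HCl to pH 5 at 0 °C
Reagents that add atoms: none
Why: Base-mediated transesterification (methanolysis) cleaves the aryl pivalates, whose phenolate leaving groups are activated by the ortho and para lactone carbonyl, much faster than the secondary alkyl silyl ether, and that silyl group also blocks translactonisation by the C4 oxygen.

Step 9
Reactants: 11 (3R,4R)-4-hydroxy-7-methoxy-3-methyl-6,8-bis(pivaloyloxy)isochroman-1-one; 13 (3R,4R)-4-(tert-butyldimethylsilyloxy)-6,8-dihydroxy-7-methoxy-3-methylisochroman-1-one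
Product: 14 (3R,4S)-4-{[(3R,4R)-4-(tert-butyldimethylsilyloxy)-8-hydroxy-7-methoxy-3-methyl-1-oxoisochroman-6-yl]oxy}-7-methoxy-3-methyl-6,8-bis(pivaloyloxy)isochroman-1-one
Conditions: PPh3 (1.5 equiv), DIAD (1.5 equiv), THF, 0 °C → rt
Reagents that add atoms: none
Why: Mitsunobu etherification, in which the oxyphosphonium of the C4 alcohol of 11 is displaced by the C6 phenolate of 13 (C6' of the product) in an SN2 step with inversion, from the face anti to both leaving group and C3 methyl, giving (4S) (3,4-trans), while the C8 hydroxyl of 13 is hydrogen-bonded to the lactone carbonyl and too weakly acidic to compete.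

Step 10
Reactants: 14 (the protected dimer from step 9)
Product: 16 (3R,4S)-4-{[(3R,4R)-4,8-dihydroxy-7-methoxy-3-methyl-1-oxoisochroman-6-yl]oxy}-6,8-dihydroxy-7-methoxy-3-methylisochroman-1-one (target CNP0139537.4), via silyl ether triphenol 15 (not isolated)
Conditions: K2CO3 (3 equiv), MeOH, 0 °C → rt; then aq. HCl (to about 1% in MeOH), rt
Reagents that add atoms: none
Why: Methanolysis (transesterification) of the two aryl pivalates is run while C4'–O is still silylated, so no C4' alkoxide can translactonise to a phthalide, and the phenolates at C6 and C8, being meta to C4a, cannot expel the C4 ether through a quinone methide; the acid stage then cleaves the silyl ether (acid-catalysed desilylation) and recloses any methanolysed lactone.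

Compound list
1 | 2-methoxyresorcinol (2-methoxybenzene-1,3-diol) | COc1c(O)cccc1O | starting material
2 | 2,4-dihydroxy-3-methoxybenzoic acid | COc1c(O)ccc(C(=O)O)c1O | intermediate
3 | 3-methoxy-2,4-bis(pivaloyloxy)benzoic pivalic anhydride | COc1c(OC(=O)C(C)(C)C)ccc(C(=O)OC(=O)C(C)(C)C)c1OC(=O)C(C)(C)C | intermediate (not isolated)
4 | 3-methoxy-2,4-bis(pivaloyloxy)benzoic acid | COc1c(OC(=O)C(C)(C)C)ccc(C(=O)O)c1OC(=O)C(C)(C)C | intermediate
5 | (R)-propylene oxide | C[C@@H]1CO1 | starting material
6 | 6-[(2R)-2-hydroxypropyl]-3-methoxy-2,4-bis(pivaloyloxy)benzoic acid | COc1c(OC(=O)C(C)(C)C)cc(C[C@@H](C)O)c(C(=O)O)c1OC(=O)C(C)(C)C | intermediate (not isolated)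
7 | (R)-7-methoxy-3-methyl-6,8-bis(pivaloyloxy)isochroman-1-one | COc1c(OC(=O)C(C)(C)C)cc2c(c1OC(=O)C(C)(C)C)C(=O)O[C@H](C)C2 | intermediate
8 | (3R)-4-bromo-7-methoxy-3-methyl-6,8-bis(pivaloyloxy)isochroman-1-one (C4 epimer mixture) | COc1c(OC(=O)C(C)(C)C)cc2c(c1OC(=O)C(C)(C)C)C(=O)O[C@H](C)C2Br | intermediate (not isolated)
9 | (3R)-4-hydroxy-7-methoxy-3-methyl-6,8-bis(pivaloyloxy)isochroman-1-one (C4 epimer mixture) | COc1c(OC(=O)C(C)(C)C)cc2c(c1OC(=O)C(C)(C)C)C(=O)O[C@H](C)C2O | intermediate
10 | (3R)-7-methoxy-3-methyl-6,8-bis(pivaloyloxy)isochromane-1,4-dione | COc1c(OC(=O)C(C)(C)C)cc2c(c1OC(=O)C(C)(C)C)C(=O)O[C@H](C)C2=O | intermediate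
11 | (3R,4R)-4-hydroxy-7-methoxy-3-methyl-6,8-bis(pivaloyloxy)isochroman-1-one | COc1c(OC(=O)C(C)(C)C)cc2c(c1OC(=O)C(C)(C)C)C(=O)O[C@H](C)[C@@H]2O | intermediate
12 | (3R,4R)-4-(tert-butyldimethylsilyloxy)-7-methoxy-3-methyl-6,8-bis(pivaloyloxy)isochroman-1-one | COc1c(OC(=O)C(C)(C)C)cc2c(c1OC(=O)C(C)(C)C)C(=O)O[C@H](C)[C@@H]2O[Si](C)(C)C(C)(C)C | intermediate
13 | (3R,4R)-4-(tert-butyldimethylsilyloxy)-6,8-dihydroxy-7-methoxy-3-methylisochroman-1-one | COc1c(O)cc2c(c1O)C(=O)O[C@H](C)[C@@H]2O[Si](C)(C)C(C)(C)C | intermediate
14 | (3R,4S)-4-{[(3R,4R)-4-(tert-butyldimethylsilyloxy)-8-hydroxy-7-methoxy-3-methyl-1-oxoisochroman-6-yl]oxy}-7-methoxy-3-methyl-6,8-bis(pivaloyloxy)isochroman-1-one | COc1c(OC(=O)C(C)(C)C)cc2c(c1OC(=O)C(C)(C)C)C(=O)O[C@H](C)[C@H]2Oc1cc2c(c(O)c1OC)C(=O)O[C@H](C)[C@@H]2O[Si](C)(C)C(C)(C)C | intermediate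
15 | (3R,4S)-4-{[(3R,4R)-4-(tert-butyldimethylsilyloxy)-8-hydroxy-7-methoxy-3-methyl-1-oxoisochroman-6-yl]oxy}-6,8-dihydroxy-7-methoxy-3-methylisochroman-1-one | COc1c(O)cc2c(c1O)C(=O)O[C@H](C)[C@H]2Oc1cc2c(c(O)c1OC)C(=O)O[C@H](C)[C@@H]2O[Si](C)(C)C(C)(C)C | intermediate (not isolated)
16 | (3R,4S)-4-{[(3R,4R)-4,8-dihydroxy-7-methoxy-3-methyl-1-oxoisochroman-6-yl]oxy}-6,8-dihydroxy-7-methoxy-3-methylisochroman-1-one | COc1c(O)cc2c(c1O)C(=O)O[C@H](C)[C@H]2Oc1cc2c(c(O)c1OC)C(=O)O[C@H](C)[C@@H]2O | target

Total step count: 10. Longest linear sequence: 10 steps (1 → 2 → 4 → 7 → 9 → 10 → 11 → 12 → 13 → 14 → 16), because the phenol partner 13 is made from the same alcohol 11 that serves as the second partner in step 9.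

Steps most likely to fail

Step 3 (key step). Palladation may be slowed by the crowded, electron-poor acid, the ortho pivalate may transfer its acyl group to the neighbouring carboxylate, or the epoxide may be consumed by the solvent before the aryl–palladium bond captures it. The fallback sets out from 4 and comes back at 7, replacing the catalytic C–H alkylation by a stoichiometric aryl-metal opening of the epoxide. Carboxylate-directed ortho iodination of 4 with [Cp*IrI2]2 (cat.) and N-iodosuccinimide in HFIP should give 6-iodo-3-methoxy-2,4-bis(pivaloyloxy)benzoic acid F1. Deprotonation and iodine–magnesium exchange with i-PrMgCl·LiCl (2 equiv, THF, −40 °C), followed by CuI-catalysed opening of (R)-propylene oxide 5 at its CH2 group and acidic work-up, should give hydroxy acid 6, which lactonises to 7.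

Step 4. Electrophilic bromination of the ring at C5 may compete with hydrogen abstraction at C4, and loss of HBr across C3–C4 from the bromide would give the achiral isocoumarin and erase the purchased stereocenter. The fallback sets out from 7 and comes back at 10, replacing halogenation and solvolysis by a direct metal-oxo C–H oxidation: CrO3 (catalytic) with H5IO6 in MeCN at low temperature should convert the benzylic CH2 of 7 straight into ketone 10, bypassing 8 and 9. This fallback makes no compound outside the list (F0).

Step 9. Elimination across C3–C4 from the oxyphosphonium (H3 is anti to the leaving group in the cis alcohol), slow SN2 displacement at the hindered secondary benzylic carbon, or etherification at the chelated hydroxyl may lower the efficiency of the coupling. The fallback sets out from 11 and comes back at 14, replacing the redox condensation by a two-stage Williamson displacement. Mesylation of 11 (MsCl, Et3N, CH2Cl2, −20 °C) should give, with retention, (3R,4R)-7-methoxy-3-methyl-1-oxo-6,8-bis(pivaloyloxy)isochroman-4-yl methanesulfonate F2. Its displacement by the more acidic C6 phenolate of 13 (Cs2CO3, DMF, 0 °C → rt) with inversion should give 14.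

Further compounds
F1 | step 3 | 6-iodo-3-methoxy-2,4-bis(pivaloyloxy)benzoic acid | COc1c(OC(=O)C(C)(C)C)cc(I)c(C(=O)O)c1OC(=O)C(C)(C)C
F0 | step 4 | none | none
F2 | step 9 | (3R,4R)-7-methoxy-3-methyl-1-oxo-6,8-bis(pivaloyloxy)isochroman-4-yl methanesulfonate | COc1c(OC(=O)C(C)(C)C)cc2c(c1OC(=O)C(C)(C)C)C(=O)O[C@H](C)[C@@H]2OS(C)(=O)=O
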